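**Plan**
- Retrosynthesis: the O4′ pivalate and the O3 sulfate are removed first, and the 3- and 5-hydroxyls are traced back to a benzyl and a methyl ether. The skeleton is then cut at C4–C4a (ring C), at O1–C2 (aryl vinyl ether) and at C2–C3 (flavone numbering).
- Forward: ring B (vanillic acid) is joined through C2–C3 to a benzyloxyacetate, ring A (3,5-dimethoxyphenol) is attached through O1–C2, and ring C is closed last through C4–C4a.
- Enabling feature: C4–C4a ties the C4 carbonyl to a ring A carbon that lies ortho to O1 and para to the C7 oxygen. In a 3,5-dimethoxyphenoxy group the two carbons ortho to the ether oxygen are equivalent and are the most electron-rich sites, so closure can give only the 5,7-dioxygenated chromone.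
- Stereochemistry: the target has no stereocentre. The only stereo element on the way, the geometry of the acrylic C=C bond, is set by the chelated enolate and is in any case equilibrated under acid.
- Endgame: BCl3 bares O3 and the chelated O5, SO3·NMe3 sulfates O3 while O4′ is still an ester, and methanolysis frees O4′.

Key step: step 8

Assumption: the sulfate monoesters 16 and 17 are drawn as free hydrogen sulfates, as the target is written. In the flask they would be ammonium or potassium salts, and the acid form of 17 would be released at the end by brief contact with a cold acidic ion-exchange resin.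

**Route**

Step 1
Reactants: 1 vanillic acid
Product: 2 3-methoxy-4-(pivaloyloxy)benzoic acid
Conditions: PivCl, aq. NaOH, THF, 0 °C; then HCl to pH 2
Reagents that add atoms: pivaloyl chloride, CC(C)(C)C(=O)Cl
Why: Schotten–Baumann acylation, in which the phenoxide is far more nucleophilic than the carboxylate, any mixed anhydride is hydrolysed in the aqueous base, and the hindered aryl pivalate should survive cold dilute hydroxide.

Step 2
Reactants: 2 3-methoxy-4-(pivaloyloxy)benzoic acid
Product: 3 4-(chlorocarbonyl)-2-methoxyphenyl pivalate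
Conditions: (COCl)2, cat. DMF, CH2Cl2, 0 °C → rt
Reagents that add atoms: oxalyl chloride, O=C(Cl)C(=O)Cl
Why: Vilsmeier-catalysed conversion of a benzoic acid into its chloride, to which the aryl pivalate and the methyl ether are inert.

Step 3
Reactants: 4 benzyl alcohol; 5 tert-butyl bromoacetate
Product: 6 tert-butyl (benzyloxy)acetate
Conditions: NaH, THF, 0 °C → rt
Reagents that add atoms: none
Why: Williamson ether synthesis, in which sodium benzyl oxide displaces the activated primary bromide by SN2 while the bulky tert-butyl ester resists transesterification.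

Step 4
Reactants: 6 tert-butyl (benzyloxy)acetate (2 equiv); 3 4-(chlorocarbonyl)-2-methoxyphenyl pivalate
Product: 7 tert-butyl 2-(benzyloxy)-3-[3-methoxy-4-(pivaloyloxy)phenyl]-3-oxopropanoate (racemic)
Conditions: LiN(SiMe3)2 (2 equiv), THF, −78 °C; then 3; aq. NH4Cl
Reagents that add atoms: none
Why: Crossed Claisen condensation (C-acylation of a lithium ester enolate by an aroyl chloride), in which the acid chloride is far more electrophilic than the hindered pivalate and the second equivalent of enolate deprotonates the more acidic product so that it is not acylated again; the new C2 stereocentre forms as a racemate and is erased in step 5.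

Step 5
Reactants: 7 tert-butyl 2-(benzyloxy)-3-[3-methoxy-4-(pivaloyloxy)phenyl]-3-oxopropanoate
Product: 8 tert-butyl (2E)-2-(benzyloxy)-3-[3-methoxy-4-(pivaloyloxy)phenyl]-3-{[(trifluoromethyl)sulfonyl]oxy}prop-2-enoate
Conditions: NaH, Et2O, 0 °C; Tf2O, −78 → 0 °C
Reagents that add atoms: trifluoromethanesulfonic anhydride, O=S(=O)(OS(=O)(=O)C(F)(F)F)C(F)(F)F
Why: Enol triflate formation by O-sulfonylation of the chelated sodium enolate of a β-keto ester, which should place the triflate cis to the ester (E); the geometry is not critical, since it is equilibrated in steps 7 and 8.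

Step 6
Reactants: 8 enol triflate; 9 3,5-dimethoxyphenol
Product: 10 tert-butyl (2E)-2-(benzyloxy)-3-(3,5-dimethoxyphenoxy)-3-[3-methoxy-4-(pivaloyloxy)phenyl]prop-2-enoate
Conditions: Pd2(dba)3 (zerovalent palladium, 2.5 mol %), 2-(di-tert-butylphosphino)-2′,4′,6′-triisopropylbiphenyl, K3PO4, toluene, 80 °C
Reagents that add atoms: none
Why: Palladium-catalysed C–O cross-coupling of a vinyl triflate with a phenol (Buchwald–Hartwig-type etherification), in which the electron-poor enol triflate adds oxidatively to zerovalent palladium and C–O reductive elimination is favoured by the bulky biaryl phosphine and the acrylate acceptor, with retention of alkene geometry; the weak, insoluble base K3PO4 should spare the pivalate and the tert-butyl ester, and any uncatalysed addition–elimination leads to the same product.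

Step 7
Reactants: 10 tert-butyl ester
Product: 11 (2E)-2-(benzyloxy)-3-(3,5-dimethoxyphenoxy)-3-[3-methoxy-4-(pivaloyloxy)phenyl]prop-2-enoic acid
Conditions: TFA, CH2Cl2, 0 °C → rt
Reagents that add atoms: none
Why: Acidolysis of a tert-butyl ester with loss of 2-methylpropene, which the benzyl ether, the aryl pivalate and the vinylogous carbonate should tolerate under anhydrous conditions; every free carbon of ring A is flanked by two oxygen substituents and should be too hindered for tert-butylation.

Step 8
Reactants: 11 (2E)-2-(benzyloxy)-3-(3,5-dimethoxyphenoxy)-3-[3-methoxy-4-(pivaloyloxy)phenyl]prop-2-enoic acid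
Product: 13 4-[3-(benzyloxy)-5,7-dimethoxy-4-oxo-4H-chromen-2-yl]-2-methoxyphenyl pivalate, via mixed trifluoroacetic anhydride 12 (not isolated)
Conditions: (CF3CO)2O, CH2Cl2, 0 °C → rt
Reagents that add atoms: none
Why: Trifluoroacetic anhydride turns acid 11 into the mixed anhydride 12, whose acyl carbon, as such or as the oxygen-stabilized acylium ion, is attacked by a ring A carbon ortho to the ether oxygen, and loss of the proton from the Wheland intermediate gives the 4-pyranone and trifluoroacetic acid. The closest known reactions are the acid-mediated cyclization of 3-aryloxycinnamic acids to flavones and the trifluoroacetic anhydride closure of 2-aryloxybenzoic acids to xanthones, both intramolecular Friedel–Crafts acylations. Ring C closes in a 6-exo-trig mode at the acyl carbon, forming C4–C4a. No stereocentre is formed, and the alkene geometry is not limiting because O-acylation or protonation of the push–pull system lowers the barrier to rotation about C2=C3, so any Z isomer funnels into the cyclizable E form with the acyl group cis to the aryloxy group. The step needs site selectivity on ring A and chemoselectivity against ring B: the two carbons ortho to the ether oxygen are equivalent by the symmetry of the 3,5-dimethoxyphenoxy group and are activated by three oxygen substituents, whereas ring B could react only through a strained five-membered indenone closure onto a ring bearing an acyloxy group. The benzyl ether, the pivalate and the methyl ethers should be inert to the anhydride at room temperature.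

Step 9
Reactants: 13 4-[3-(benzyloxy)-5,7-dimethoxy-4-oxo-4H-chromen-2-yl]-2-methoxyphenyl pivalate
Product: 15 4-(3,5-dihydroxy-7-methoxy-4-oxo-4H-chromen-2-yl)-2-methoxyphenyl pivalate, via 3-hydroxyflavone 14 (not isolated)
Conditions: BCl3, C6HMe5, CH2Cl2, −78 °C → rt; then H2O
Reagents that add atoms: none
Why: Chelation-controlled Lewis acid ether cleavage, in which BCl3 bound at the C4 carbonyl first removes the 3-benzyl group (trapped by pentamethylbenzene) and then the peri 5-methyl group through a six-membered chelate, while the unchelated 7- and 3′-methyl ethers and the pivalate should remain.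

Step 10
Reactants: 15 4-(3,5-dihydroxy-7-methoxy-4-oxo-4H-chromen-2-yl)-2-methoxyphenyl pivalate
Product: 16 4-[5-hydroxy-7-methoxy-4-oxo-3-(sulfooxy)-4H-chromen-2-yl]-2-methoxyphenyl pivalate
Conditions: SO3·NMe3, Et3N, DMF, 60 °C
Reagents that add atoms: sulfur trioxide–trimethylamine complex, C[N+](C)(C)S(=O)(=O)[O-]
Why: O-sulfonation of a hydroxyl group with a sulfur trioxide–amine complex, which should take place only at the 3-hydroxyl because the 5-hydroxyl is locked in a strong hydrogen bond to the C4 carbonyl and is characteristically unreactive, and O4′ is blocked as the pivalate.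

Step 11
Reactants: 16 4-[5-hydroxy-7-methoxy-4-oxo-3-(sulfooxy)-4H-chromen-2-yl]-2-methoxyphenyl pivalate
Product: 17 rhamnazin 3-O-sulfate (5-hydroxy-2-(4-hydroxy-3-methoxyphenyl)-7-methoxy-4-oxo-4H-chromen-3-yl hydrogen sulfate)
Conditions: K2CO3, MeOH, argon, 0 °C → rt; then H+-form sulfonic acid resin, 0 °C
Reagents that add atoms: none
Why: Base-mediated methanolysis (transesterification) of the aryl pivalate, to which the sulfate monoester anion is inert, followed by brief cold cation exchange to give the acid form.

**Compound list**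
1 | vanillic acid | COc1cc(C(=O)O)ccc1O | starting material
2 | 3-methoxy-4-(pivaloyloxy)benzoic acid | COc1cc(C(=O)O)ccc1OC(=O)C(C)(C)C | intermediate
3 | 4-(chlorocarbonyl)-2-methoxyphenyl pivalate | COc1cc(C(=O)Cl)ccc1OC(=O)C(C)(C)C | intermediate
4 | benzyl alcohol | OCc1ccccc1 | starting material
5 | tert-butyl bromoacetate | CC(C)(C)OC(=O)CBr | starting material
6 | tert-butyl (benzyloxy)acetate | CC(C)(C)OC(=O)COCc1ccccc1 | intermediate
7 | tert-butyl 2-(benzyloxy)-3-[3-methoxy-4-(pivaloyloxy)phenyl]-3-oxopropanoate (racemic) | CC(C)(C)OC(=O)C(OCc1ccccc1)C(=O)c1ccc(OC(=O)C(C)(C)C)c(OC)c1 | intermediate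
8 | tert-butyl (2E)-2-(benzyloxy)-3-[3-methoxy-4-(pivaloyloxy)phenyl]-3-{[(trifluoromethyl)sulfonyl]oxy}prop-2-enoate | CC(C)(C)OC(=O)/C(OCc1ccccc1)=C(\OS(=O)(=O)C(F)(F)F)c1ccc(OC(=O)C(C)(C)C)c(OC)c1 | intermediate
9 | 3,5-dimethoxyphenol | COc1cc(O)cc(OC)c1 | starting material
10 | tert-butyl (2E)-2-(benzyloxy)-3-(3,5-dimethoxyphenoxy)-3-[3-methoxy-4-(pivaloyloxy)phenyl]prop-2-enoate | CC(C)(C)OC(=O)/C(OCc1ccccc1)=C(\Oc1cc(OC)cc(OC)c1)c1ccc(OC(=O)C(C)(C)C)c(OC)c1 | intermediate
11 | (2E)-2-(benzyloxy)-3-(3,5-dimethoxyphenoxy)-3-[3-methoxy-4-(pivaloyloxy)phenyl]prop-2-enoic acid | OC(=O)/C(OCc1ccccc1)=C(\Oc1cc(OC)cc(OC)c1)c1ccc(OC(=O)C(C)(C)C)c(OC)c1 | intermediate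
12 | mixed anhydride of 11 with trifluoroacetic acid (not isolated) | O=C(OC(=O)C(F)(F)F)/C(OCc1ccccc1)=C(\Oc1cc(OC)cc(OC)c1)c1ccc(OC(=O)C(C)(C)C)c(OC)c1 | intermediate
13 | 4-[3-(benzyloxy)-5,7-dimethoxy-4-oxo-4H-chromen-2-yl]-2-methoxyphenyl pivalate | COc1cc(OC)c2c(=O)c(OCc3ccccc3)c(-c3ccc(OC(=O)C(C)(C)C)c(OC)c3)oc2c1 | intermediate
14 | 4-(3-hydroxy-5,7-dimethoxy-4-oxo-4H-chromen-2-yl)-2-methoxyphenyl pivalate (not isolated) | COc1cc(OC)c2c(=O)c(O)c(-c3ccc(OC(=O)C(C)(C)C)c(OC)c3)oc2c1 | intermediate
15 | 4-(3,5-dihydroxy-7-methoxy-4-oxo-4H-chromen-2-yl)-2-methoxyphenyl pivalate | COc1cc(O)c2c(=O)c(O)c(-c3ccc(OC(=O)C(C)(C)C)c(OC)c3)oc2c1 | intermediate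
16 | 4-[5-hydroxy-7-methoxy-4-oxo-3-(sulfooxy)-4H-chromen-2-yl]-2-methoxyphenyl pivalate | COc1cc(O)c2c(=O)c(OS(=O)(=O)O)c(-c3ccc(OC(=O)C(C)(C)C)c(OC)c3)oc2c1 | intermediate
17 | rhamnazin 3-O-sulfate | COc1cc(O)c2c(=O)c(OS(=O)(=O)O)c(-c3ccc(O)c(OC)c3)oc2c1 | target

**Step count**
Total: 11 steps. Longest linear sequence: 10 steps (1, 2, 4, 5, 6, 7, 8, 9, 10, 11 from vanillic acid); step 3 is a one-step branch.

**Steps most likely to fail**

Step 6. The phenoxide may attack the triflyl sulfur or the pivaloyl carbonyl instead of entering the palladium cycle, and C–O reductive elimination at a tetrasubstituted, α-oxygenated carbon may be slow, so that 7 is returned or no ether forms. The fallback sets out from 3 and 9 and comes back at 14. It leaves the C3 oxygen out until ring C is closed, so that the aryloxy group enters at an unhindered, strongly electrophilic β-carbon.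
- The lithium enolate of tert-butyl acetate (LiN(SiMe3)2, THF, −78 °C) is acylated by 3 to tert-butyl 3-[3-methoxy-4-(pivaloyloxy)phenyl]-3-oxopropanoate F1.
- NaH and Tf2O give the enol triflate tert-butyl (2Z)-3-[3-methoxy-4-(pivaloyloxy)phenyl]-3-{[(trifluoromethyl)sulfonyl]oxy}prop-2-enoate F2.
- Phenol 9 with K2CO3 in DMF displaces the triflate by addition–elimination to tert-butyl (2Z)-3-(3,5-dimethoxyphenoxy)-3-[3-methoxy-4-(pivaloyloxy)phenyl]prop-2-enoate F3.
- TFA frees (2Z)-3-(3,5-dimethoxyphenoxy)-3-[3-methoxy-4-(pivaloyloxy)phenyl]prop-2-enoic acid F4.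
- Trifluoroacetic anhydride closes ring C through the same C4–C4a bond to 4-(5,7-dimethoxy-4-oxo-4H-chromen-2-yl)-2-methoxyphenyl pivalate F5.
- Dimethyldioxirane in acetone epoxidizes C2=C3 to the racemic 4-(2,3-epoxy-5,7-dimethoxy-4-oxochroman-2-yl)-2-methoxyphenyl pivalate F6, which catalytic p-toluenesulfonic acid opens to the flavonol 14.
- BCl3 then removes only the 5-methyl group to give 15, as in the second half of step 9.

Step 10. The hydrogen-bonded, enolic 3-hydroxyl may react incompletely with the amine complex, and the polar salt may be lost or hydrolysed on isolation. The fallback sets out from 15 and comes back at 16; it goes through a neutral, chromatographable sulfate diester.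
- 2,2,2-Trichloroethyl chlorosulfate with Et3N and DMAP in THF at 0 °C should give 4-[5-hydroxy-7-methoxy-4-oxo-3-{[(2,2,2-trichloroethoxy)sulfonyl]oxy}-4H-chromen-2-yl]-2-methoxyphenyl pivalate F7.
- Zn dust and ammonium formate in methanol remove the trichloroethyl group by reductive fragmentation and leave the sulfate monoester 16.

Step 4. The enolate may be acylated on oxygen or twice, may attack the aryl pivalate, or may undergo Wittig rearrangement of the benzyl ether on warming. The fallback sets out from 3 and 6 and comes back at 7; it replaces the acylation by an aldol addition and an oxidation.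
- Rosenmund hydrogenation of 3 (H2, Pd/BaSO4, 2,6-lutidine, toluene) gives 4-formyl-2-methoxyphenyl pivalate F8.
- The lithium enolate of 6 (LiN(SiMe3)2, THF, −78 °C) adds to the aldehyde, which cannot be acylated twice, to give tert-butyl 2-(benzyloxy)-3-hydroxy-3-[3-methoxy-4-(pivaloyloxy)phenyl]propanoate F9 as a mixture of racemic diastereomers.
- Dess–Martin periodinane in CH2Cl2 oxidizes the benzylic alcohol to 7.

**Further compounds**
F1 | step 6 | tert-butyl 3-[3-methoxy-4-(pivaloyloxy)phenyl]-3-oxopropanoate | CC(C)(C)OC(=O)CC(=O)c1ccc(OC(=O)C(C)(C)C)c(OC)c1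
F2 | step 6 | tert-butyl (2Z)-3-[3-methoxy-4-(pivaloyloxy)phenyl]-3-{[(trifluoromethyl)sulfonyl]oxy}prop-2-enoate | CC(C)(C)OC(=O)/C=C(\OS(=O)(=O)C(F)(F)F)c1ccc(OC(=O)C(C)(C)C)c(OC)c1
F3 | step 6 | tert-butyl (2Z)-3-(3,5-dimethoxyphenoxy)-3-[3-methoxy-4-(pivaloyloxy)phenyl]prop-2-enoate | CC(C)(C)OC(=O)/C=C(\Oc1cc(OC)cc(OC)c1)c1ccc(OC(=O)C(C)(C)C)c(OC)c1
F4 | step 6 | (2Z)-3-(3,5-dimethoxyphenoxy)-3-[3-methoxy-4-(pivaloyloxy)phenyl]prop-2-enoic acid | OC(=O)/C=C(\Oc1cc(OC)cc(OC)c1)c1ccc(OC(=O)C(C)(C)C)c(OC)c1
F5 | step 6 | 4-(5,7-dimethoxy-4-oxo-4H-chromen-2-yl)-2-methoxyphenyl pivalate | COc1cc(OC)c2c(=O)cc(-c3ccc(OC(=O)C(C)(C)C)c(OC)c3)oc2c1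
F6 | step 6 | 4-(2,3-epoxy-5,7-dimethoxy-4-oxochroman-2-yl)-2-methoxyphenyl pivalate (racemic) | COc1cc(OC)c2C(=O)C3OC3(c3ccc(OC(=O)C(C)(C)C)c(OC)c3)Oc2c1
F7 | step 10 | 4-[5-hydroxy-7-methoxy-4-oxo-3-{[(2,2,2-trichloroethoxy)sulfonyl]oxy}-4H-chromen-2-yl]-2-methoxyphenyl pivalate | COc1cc(O)c2c(=O)c(OS(=O)(=O)OCC(Cl)(Cl)Cl)c(-c3ccc(OC(=O)C(C)(C)C)c(OC)c3)oc2c1
F8 | step 4 | 4-formyl-2-methoxyphenyl pivalate | COc1cc(C=O)ccc1OC(=O)C(C)(C)C
F9 | step 4 | tert-butyl 2-(benzyloxy)-3-hydroxy-3-[3-methoxy-4-(pivaloyloxy)phenyl]propanoate (mixture of racemic diastereomers) | CC(C)(C)OC(=O)C(OCc1ccccc1)C(O)c1ccc(OC(=O)C(C)(C)C)c(OC)c1
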